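**Retrosynthetic overview**
- The coumestan core is opened across three bonds at once (C3–aryl C–C, furan C–O, lactone C–O), giving an open-chain o-hydroxyaryl β-keto ester and free resorcinol. One iron-catalysed oxidative operation closes the furan and the pyranone together.
- The β-keto ester comes from a chromanyl methyl ketone and diethyl carbonate (Claisen).
- The ketone comes from commercial, C2-symmetric 2',6'-dihydroxy-4'-methoxyacetophenone and isoprene. The symmetry fixes where the pyran oxygen, OMe and free OH sit.
- Ring order: dihydropyran first (step 1), then furan and pyranone together (step 3). Both benzene rings are bought.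

Assumption: the target has no stereocentre (it is achiral), so no enantiocontrol is needed and the SMILES carry no stereodescriptors.

**Step 1**
Reactants: 1 1-(2,6-dihydroxy-4-methoxyphenyl)ethan-1-one (2',6'-dihydroxy-4'-methoxyacetophenone); 2 isoprene (2-methylbuta-1,3-diene)
Product: 3 1-(7-hydroxy-5-methoxy-2,2-dimethyl-3,4-dihydro-2H-chromen-8-yl)ethan-1-one
Conditions: isoprene (1.2 equiv), Amberlyst-15, THF/heptane, 65 °C, sealed tube
Reagents that add atoms: none
Why: Acid-catalysed Friedel–Crafts prenylation by the isoprene-derived tertiary cation followed by Markovnikov cycloetherification (one-pot chroman annulation); because 1 is C2-symmetric its two free ring positions are equivalent and the prenyl group, flanked by OH and OMe, can only close onto the OH, so 3 is the only mono-chroman regioisomer and no stereocentre is created.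

**Step 2**
Reactants: 3 1-(7-hydroxy-5-methoxy-2,2-dimethyl-3,4-dihydro-2H-chromen-8-yl)ethan-1-one
Product: 4 ethyl 3-(7-hydroxy-5-methoxy-2,2-dimethyl-3,4-dihydro-2H-chromen-8-yl)-3-oxopropanoate
Conditions: NaH (4 equiv), (EtO)2CO (4 equiv), THF, 0 → 45 °C; then ice-cold 1 M HCl
Reagents that add atoms: diethyl carbonate CCOC(=O)OCC
Why: Crossed Claisen condensation (C-ethoxycarbonylation) of the methyl ketone enolate with diethyl carbonate; the product sits in the flask as its phenoxide/β-keto ester enolate dianion, which cannot lactonise, and the cold quench without heating releases the open-chain keto ester rather than the 4-hydroxycoumarin.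

**Step 3**
Reactants: 4 ethyl 3-(7-hydroxy-5-methoxy-2,2-dimethyl-3,4-dihydro-2H-chromen-8-yl)-3-oxopropanoate; 5 resorcinol (benzene-1,3-diol)
Product: 8 target pyrano-coumestan (9-hydroxy-3-methoxycoumestan bearing an O–C(CH3)2–CH2–CH2 bridge from C1–O to C2), via α-aryl keto ester 6 (not isolated), via benzofuran hydroxy ester 7 (not isolated)
Conditions: resorcinol (3 equiv), FeCl3·6H2O (20 mol%), (t-BuO)2 (2.2 equiv), ClCH2CH2Cl, 100 °C, sealed tube, Ar
Reagents that add atoms: none
Why: Iron-catalysed tandem oxidative coupling–annulation of a phenol with a β-keto ester: the Fe(III)-bound keto ester is oxidised at its α-carbon by t-BuO• and captured by resorcinol at C4 (ortho to one OH, para to the other) to give 6, the neighbouring phenol cyclodehydrates onto the aryl ketone to give benzofuran 7, and the chroman 7-OH then lactonises onto the adjacent ester with loss of ethanol, so furan and pyranone both close in this one operation; no stereocentre is involved.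

**Compound list**
1 | 1-(2,6-dihydroxy-4-methoxyphenyl)ethan-1-one | CC(=O)c1c(O)cc(OC)cc1O | starting material
2 | isoprene (2-methylbuta-1,3-diene) | C=CC(C)=C | starting material
3 | 1-(7-hydroxy-5-methoxy-2,2-dimethyl-3,4-dihydro-2H-chromen-8-yl)ethan-1-one | CC(=O)c1c(O)cc(OC)c2CCC(C)(C)Oc12 | intermediate
4 | ethyl 3-(7-hydroxy-5-methoxy-2,2-dimethyl-3,4-dihydro-2H-chromen-8-yl)-3-oxopropanoate | CCOC(=O)CC(=O)c1c(O)cc(OC)c2CCC(C)(C)Oc12 | intermediate
5 | resorcinol (benzene-1,3-diol) | Oc1cccc(O)c1 | starting material
6 | ethyl 2-(2,4-dihydroxyphenyl)-3-(7-hydroxy-5-methoxy-2,2-dimethyl-3,4-dihydro-2H-chromen-8-yl)-3-oxopropanoate | CCOC(=O)C(c1ccc(O)cc1O)C(=O)c1c(O)cc(OC)c2CCC(C)(C)Oc12 | intermediate (not isolated)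
7 | ethyl 6-hydroxy-2-(7-hydroxy-5-methoxy-2,2-dimethyl-3,4-dihydro-2H-chromen-8-yl)-1-benzofuran-3-carboxylate | CCOC(=O)c1c(-c2c(O)cc(OC)c3CCC(C)(C)Oc23)oc2cc(O)ccc12 | intermediate (not isolated)
8 | 9-hydroxy-3-methoxy-6H-benzofuro[3,2-c]chromen-6-one (coumestan numbering) with a 2,2-dimethyl-3,4-dihydro-2H-pyran ring fused at C1 (ring O) and C2 (CH2) | COc1cc2oc(=O)c3c4ccc(O)cc4oc3c2c2c1CCC(C)(C)O2 | target

**Step count and risks**
Total step count: 3. Longest linear sequence: 3.

Most likely to fail, in order:

Step 3 is the riskiest. Resorcinol is an excellent Pechmann substrate and FeCl3 can catalyse that condensation; the hydrated catalyst and the hindered, chelated ketone of 4 are relied on to suppress it. The free phenols can also annulate twice or over-oxidise, t-BuO• can attack the chroman benzylic CH2, and coupling at resorcinol C2 would give the 7-hydroxy isomer. If 4 lactonises before coupling, the resulting 3-aryl-4-hydroxycoumarin still dehydrates to 8, so both orders converge. The fallback leaves the oxidative manifold for a cross-coupling domino that still closes furan and pyranone together. It sets out from compound 4. Commercial 3-bromo-4-iodophenol is benzylated (BnBr, K2CO3, acetone) to 4-(benzyloxy)-2-bromo-1-iodobenzene F1. Compound 4 and F1 with CuI (10 mol%), K2CO3, THF, 100 °C undergo Hurtley-type C-arylation at the C–I carbon, intramolecular Ullmann O-arylation of the enol at the C–Br carbon, and lactonisation, giving 9-(benzyloxy)-3-methoxy pyrano-coumestan F2. Hydrogenolysis (H2, Pd/C, EtOAc/THF, rt) removes the benzyl group and comes back to the route at compound 8.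

Step 2 can overshoot to the 4-hydroxycoumarin (via O-ethoxycarbonylation of the phenoxide and intramolecular Claisen, or on acidic work-up), or stall at the hindered dianion. The fallback masks the phenol so that lactonisation is impossible. It sets out from compound 3. Benzylation (BnBr, K2CO3, DMF, 60 °C) gives 1-[7-(benzyloxy)-5-methoxy-2,2-dimethyl-3,4-dihydro-2H-chromen-8-yl]ethan-1-one F3. This can be driven hard (NaH, (EtO)2CO, toluene, reflux) to ethyl 3-[7-(benzyloxy)-5-methoxy-2,2-dimethyl-3,4-dihydro-2H-chromen-8-yl]-3-oxopropanoate F4. Neutral hydrogenolysis (H2 1 atm, Pd/C, EtOAc, rt) comes back to the route at compound 4.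

Step 1 can stop at low conversion or run on to the bis-chroman through the second OH. The fallback replaces cationic prenylation by a condensation/electrocyclisation route. It sets out from compound 1. Condensation with 3-methylbut-2-enal (ethylenediammonium diacetate cat., toluene, reflux; Knoevenagel-type condensation then oxa-6π electrocyclisation) gives 1-(7-hydroxy-5-methoxy-2,2-dimethyl-2H-chromen-8-yl)ethan-1-one F5, again a single regioisomer by symmetry. Hydrogenation of the chromene C3=C4 bond (H2 1 atm, Pd/C, EtOAc, rt) comes back to the route at compound 3.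

**Further compounds**
F1 | step 3 | 4-(benzyloxy)-2-bromo-1-iodobenzene | Ic1ccc(OCc2ccccc2)cc1Br
F2 | step 3 | 9-(benzyloxy)-3-methoxy pyrano-coumestan (9-O-benzyl ether of 8) | COc1cc2oc(=O)c3c4ccc(OCc5ccccc5)cc4oc3c2c2c1CCC(C)(C)O2
F3 | step 2 | 1-[7-(benzyloxy)-5-methoxy-2,2-dimethyl-3,4-dihydro-2H-chromen-8-yl]ethan-1-one | CC(=O)c1c(OCc3ccccc3)cc(OC)c2CCC(C)(C)Oc12
F4 | step 2 | ethyl 3-[7-(benzyloxy)-5-methoxy-2,2-dimethyl-3,4-dihydro-2H-chromen-8-yl]-3-oxopropanoate | CCOC(=O)CC(=O)c1c(OCc3ccccc3)cc(OC)c2CCC(C)(C)Oc12
F5 | step 1 | 1-(7-hydroxy-5-methoxy-2,2-dimethyl-2H-chromen-8-yl)ethan-1-one | CC(=O)c1c(O)cc(OC)c2C=CC(C)(C)Oc12
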